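**Strategy.** The synthesis rests on cutting ring A (the benzoate that carries the 2-acyloxypropyl chain) at its C6–CH2 bond. In that ring C2 and C4 are oxygenated, so C6–H is the only C–H bond ortho to the C1 carboxyl, and the C6 substituent, (R)-CH2–CH(O)–CH3, is (R)-propylene oxide opened at its CH2 end. One carboxylate-directed palladium-catalysed C–H alkylation of 2,4-bis(benzyloxy)benzoic acid with the epoxide therefore forges the aryl–CH2 bond and the lactone C–O bond, giving the protected 6-hydroxymellein with its stereocentre intact. Ring B, carrying the 4-hydroxy-2-oxopentyl chain, is assembled by toluate acylation, and the fragments are joined by esterification before one global hydrogenolysis.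

Key step: step 2

Remark: all four stereocentres of the target are (R); methyl orsellinate, (S)-pent-4-en-2-ol and both enantiomeric 3-hydroxybutanoate esters are taken as purchasable.

Step 1
Reactants: 1 2,4-dihydroxybenzoic acid
Product: 3 2,4-bis(benzyloxy)benzoic acid, via tribenzyl compound 2 (not isolated)
Conditions: BnBr, K2CO3, DMF, 70 °C; aqueous work-up; crude, KOH, MeOH/THF/H2O, reflux; HCl
Reagents that add atoms: benzyl bromide, BrCc1ccccc1; potassium hydroxide, [K+].[OH-]
Why: Williamson O-alkylation of both phenols and the carboxylate, then saponification of the benzyl ester, is routine and should leave the two aryl benzyl ethers untouched.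

Step 2
Reactants: 3 2,4-bis(benzyloxy)benzoic acid; 4 (R)-propylene oxide
Product: 6 (3R)-6,8-bis(benzyloxy)-3-methyl-3,4-dihydroisocoumarin, via hydroxy acid 5 (not isolated)
Conditions: Pd(OAc)2 (10 mol%), N-acetyl-L-tert-leucine (20 mol%), KOAc, (CF3)2CHOH, 75 °C, sealed tube
Reagents that add atoms: none
Why: The potassium carboxylate of 3 binds divalent palladium and, helped by the N-acetyl amino acid ligand, should undergo concerted metalation–deprotonation at C6–H to a five-membered palladacycle; its aryl–palladium bond opens the epoxide at the CH2 terminus in an SN2 manner without change of oxidation state, and protonolysis releases hydroxy acid 5. The closest known reaction type is the carboxylate-directed ortho C–H alkylation of benzoic acids with terminal epoxides, which gives 3-substituted 3,4-dihydroisocoumarins. The six-membered lactone closes by 6-exo-trig attack of the side-chain oxygen of 5 on the carboxyl carbon under the reaction conditions. No stereocentre is created: C3 of 6 is the epoxide CH carbon, whose C–O bond is never broken, so (R)-propylene oxide should deliver the (R) lactone. Site selectivity comes from the C2 benzyloxy group, which leaves C6–H as the only ortho C–H bond and excludes double alkylation; regioselectivity on the epoxide comes from attack at the less hindered carbon.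

Step 3
Reactants: 6 (3R)-6,8-bis(benzyloxy)-3-methyl-3,4-dihydroisocoumarin
Product: 9 2,4-bis(benzyloxy)-6-[(2R)-2-(tert-butyldimethylsilyloxy)propyl]benzoic acid, via potassium carboxylate 7 (not isolated), via bis-silyl compound 8 (not isolated)
Conditions: KOH (1.1 equiv), THF/MeOH/H2O, 50 °C; evaporate, PhMe azeotrope; TBSOTf, 2,6-lutidine, CH2Cl2, 0 °C; K2CO3, MeOH/H2O, rt; HCl to pH 4, 0 °C
Reagents that add atoms: potassium hydroxide, [K+].[OH-]; tert-butyldimethylsilyl trifluoromethanesulfonate, CC(C)(C)[Si](C)(C)OS(=O)(=O)C(F)(F)F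
Why: Lactone saponification to the potassium hydroxy carboxylate 7, silylation of that salt at both oxygens and selective hydrolysis of the labile silyl ester of 8 is the standard seco-acid protection sequence; 7 is carried on as the salt and never acidified, which should prevent relactonization, and the stereocentre is not involved.

Step 4
Reactants: 10 ethyl (S)-3-hydroxybutanoate
Product: 11 benzyl (S)-3-hydroxybutanoate
Conditions: BnOH, Ti(OiPr)4 (cat.), 100 °C, EtOH distilled off
Reagents that add atoms: benzyl alcohol, OCc1ccccc1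
Why: Titanate-catalysed transesterification exchanges the ester alkoxy group under neutral conditions that tolerate the free β-hydroxyl and leave the stereocentre untouched.

Step 5
Reactants: 9 2,4-bis(benzyloxy)-6-[(2R)-2-(tert-butyldimethylsilyloxy)propyl]benzoic acid; 11 benzyl (S)-3-hydroxybutanoate
Product: 12 benzyl (3R)-3-({2,4-bis(benzyloxy)-6-[(2R)-2-(tert-butyldimethylsilyloxy)propyl]benzoyl}oxy)butanoate
Conditions: PPh3, DIAD, PhMe, 0 °C to rt
Reagents that add atoms: none
Why: In this Mitsunobu esterification the hindered carboxylate acts only as an oxygen nucleophile in an SN2 displacement at the activated secondary carbon, so the (S) alcohol should be inverted to the (R) ester and the di-ortho-substituted carboxyl carbon never has to be attacked.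

Step 6
Reactants: 12 benzyl (3R)-3-({2,4-bis(benzyloxy)-6-[(2R)-2-(tert-butyldimethylsilyloxy)propyl]benzoyl}oxy)butanoate
Product: 13 benzyl (3R)-3-({2,4-bis(benzyloxy)-6-[(2R)-2-hydroxypropyl]benzoyl}oxy)butanoate
Conditions: HF·pyridine, pyridine, THF, 0 °C to rt
Reagents that add atoms: none
Why: Fluoride-mediated desilylation in a buffered, weakly acidic medium should free the secondary alcohol without forming an alkoxide that could attack the neighbouring aryl ester; 13 is used promptly.

Step 7
Reactants: 14 methyl 2,4-dihydroxy-6-methylbenzoate (methyl orsellinate)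
Product: 16 2,4-bis(benzyloxy)-6-methylbenzoic acid, via methyl ester 15 (not isolated)
Conditions: BnBr, K2CO3, DMF, 60 °C; aqueous work-up; crude, KOH, DMSO/H2O, 90 °C; HCl
Reagents that add atoms: benzyl bromide, BrCc1ccccc1; potassium hydroxide, [K+].[OH-]
Why: Williamson benzylation of both phenols followed by forcing saponification of the hindered methyl ester should give the acid, the aryl benzyl ethers being stable to hydroxide.

Step 8
Reactants: 16 2,4-bis(benzyloxy)-6-methylbenzoic acid; 17 (S)-pent-4-en-2-ol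
Product: 18 (2R)-pent-4-en-2-yl 2,4-bis(benzyloxy)-6-methylbenzoate
Conditions: PPh3, DIAD, THF, 0 °C to rt
Reagents that add atoms: none
Why: Mitsunobu esterification of a di-ortho-substituted benzoic acid with a homoallylic secondary alcohol should proceed by SN2 inversion to the (R) ester; the pentenyl group is a base-stable precursor of the 3-oxybutanoic acid unit.

Step 9
Reactants: 19 methyl (R)-3-hydroxybutanoate
Product: 20 methyl (R)-3-(benzyloxy)butanoate
Conditions: BnOC(=NH)CCl3, TfOH (cat.), CH2Cl2/cyclohexane, 0 °C to rt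
Reagents that add atoms: benzyl 2,2,2-trichloroacetimidate, N=C(OCc1ccccc1)C(Cl)(Cl)Cl
Why: Acid-catalysed benzylation with the trichloroacetimidate avoids the basic conditions under which a β-hydroxy ester would eliminate, and the C–O bond at the stereocentre is kept.

Step 10
Reactants: 20 methyl (R)-3-(benzyloxy)butanoate
Product: 21 (R)-3-(benzyloxy)-N-methoxy-N-methylbutanamide
Conditions: MeNHOMe·HCl, iPrMgCl, THF, −20 to 0 °C
Reagents that add atoms: N,O-dimethylhydroxylamine hydrochloride, CNOC.Cl
Why: Weinreb amide formation by direct aminolysis of the ester with the chloromagnesium amide should proceed at low temperature without β-elimination or loss of configuration.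

Step 11
Reactants: 18 (2R)-pent-4-en-2-yl 2,4-bis(benzyloxy)-6-methylbenzoate; 21 (R)-3-(benzyloxy)-N-methoxy-N-methylbutanamide
Product: 23 (2R)-pent-4-en-2-yl 2,4-bis(benzyloxy)-6-[(4R)-4-(benzyloxy)-2-oxopentyl]benzoate, via lithiated toluate 22 (not isolated)
Conditions: LiN(iPr)2 (1.3 equiv), THF, −78 °C; then 21, −78 °C; AcOH quench
Reagents that add atoms: none
Why: Lateral lithiation of the ortho-toluate gives a stabilised benzylic anion that should acylate the Weinreb amide once, because the chelated tetrahedral adduct releases the ketone only on quench (toluate anion acylation); no stereocentre is formed or touched.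

Step 12
Reactants: 23 (2R)-pent-4-en-2-yl 2,4-bis(benzyloxy)-6-[(4R)-4-(benzyloxy)-2-oxopentyl]benzoate
Product: 26 (3R)-3-({2,4-bis(benzyloxy)-6-[(4R)-4-(benzyloxy)-2-oxopentyl]benzoyl}oxy)butanoic acid, via diol 24 (not isolated), via aldehyde 25 (not isolated)
Conditions: OsO4 (cat.), NaIO4, 2,6-lutidine, dioxane/H2O, rt; extractive work-up; crude, NaClO2, NaH2PO4, 2-methyl-2-butene, t-BuOH/H2O, 0 °C to rt
Reagents that add atoms: osmium tetroxide, O=[Os](=O)(=O)=O; sodium periodate NaIO4, [Na+].[O-]I(=O)(=O)=O; sodium chlorite NaClO2, [Na+].[O-]Cl=O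
Why: Lemieux–Johnson cleavage of the terminal alkene and immediate Pinnick oxidation of the crude β-acyloxy aldehyde should turn the pentenyl group into the 3-acyloxybutanoic acid without affecting the benzyl ethers, the ketone or either stereocentre.

Step 13
Reactants: 13 benzyl (3R)-3-({2,4-bis(benzyloxy)-6-[(2R)-2-hydroxypropyl]benzoyl}oxy)butanoate; 26 (3R)-3-({2,4-bis(benzyloxy)-6-[(4R)-4-(benzyloxy)-2-oxopentyl]benzoyl}oxy)butanoic acid
Product: 27 hexabenzyl-protected Hansforester I
Conditions: DCC, DMAP (cat.), CH2Cl2, 0 °C to rt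
Reagents that add atoms: none
Why: Steglich esterification of an unhindered aliphatic acid with a secondary alcohol breaks no bond at a stereocentre, and low temperature with sub-stoichiometric DMAP should limit β-elimination of the activated acid and translactonization of 13.

Step 14
Reactants: 27 hexabenzyl-protected Hansforester I
Product: 28 Hansforester I
Conditions: H2 (1 atm), Pd(OH)2/C, EtOAc/THF, rt
Reagents that add atoms: none
Why: Catalytic hydrogenolysis should cleave the four aryl benzyl ethers, the alkyl benzyl ether and the benzyl ester in one operation, while the aliphatic ketone, the ester links and the non-benzylic C–O stereocentres stay intact.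

**Compound list**

1 | 2,4-dihydroxybenzoic acid | O=C(O)c1ccc(O)cc1O | starting material
2 | benzyl 2,4-bis(benzyloxy)benzoate | O=C(OCc1ccccc1)c1ccc(OCc2ccccc2)cc1OCc1ccccc1 | intermediate
3 | 2,4-bis(benzyloxy)benzoic acid | O=C(O)c1ccc(OCc2ccccc2)cc1OCc1ccccc1 | intermediate
4 | (R)-propylene oxide | C[C@@H]1CO1 | starting material
5 | 2,4-bis(benzyloxy)-6-[(2R)-2-hydroxypropyl]benzoic acid | C[C@@H](O)Cc1cc(OCc2ccccc2)cc(OCc2ccccc2)c1C(=O)O | intermediate
6 | (3R)-6,8-bis(benzyloxy)-3-methyl-3,4-dihydroisocoumarin | C[C@@H]1Cc2cc(OCc3ccccc3)cc(OCc3ccccc3)c2C(=O)O1 | intermediate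
7 | potassium 2,4-bis(benzyloxy)-6-[(2R)-2-hydroxypropyl]benzoate | C[C@@H](O)Cc1cc(OCc2ccccc2)cc(OCc2ccccc2)c1C(=O)[O-].[K+] | intermediate
8 | tert-butyldimethylsilyl 2,4-bis(benzyloxy)-6-[(2R)-2-(tert-butyldimethylsilyloxy)propyl]benzoate | C[C@@H](O[Si](C)(C)C(C)(C)C)Cc1cc(OCc2ccccc2)cc(OCc2ccccc2)c1C(=O)O[Si](C)(C)C(C)(C)C | intermediate
9 | 2,4-bis(benzyloxy)-6-[(2R)-2-(tert-butyldimethylsilyloxy)propyl]benzoic acid | C[C@@H](O[Si](C)(C)C(C)(C)C)Cc1cc(OCc2ccccc2)cc(OCc2ccccc2)c1C(=O)O | intermediate
10 | ethyl (S)-3-hydroxybutanoate | C[C@H](O)CC(=O)OCC | starting material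
11 | benzyl (S)-3-hydroxybutanoate | C[C@H](O)CC(=O)OCc1ccccc1 | intermediate
12 | benzyl (3R)-3-({2,4-bis(benzyloxy)-6-[(2R)-2-(tert-butyldimethylsilyloxy)propyl]benzoyl}oxy)butanoate | C[C@@H](O[Si](C)(C)C(C)(C)C)Cc1cc(OCc2ccccc2)cc(OCc2ccccc2)c1C(=O)O[C@H](C)CC(=O)OCc1ccccc1 | intermediate
13 | benzyl (3R)-3-({2,4-bis(benzyloxy)-6-[(2R)-2-hydroxypropyl]benzoyl}oxy)butanoate | C[C@@H](O)Cc1cc(OCc2ccccc2)cc(OCc2ccccc2)c1C(=O)O[C@H](C)CC(=O)OCc1ccccc1 | intermediate
14 | methyl 2,4-dihydroxy-6-methylbenzoate (methyl orsellinate) | Cc1cc(O)cc(O)c1C(=O)OC | starting material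
15 | methyl 2,4-bis(benzyloxy)-6-methylbenzoate | Cc1cc(OCc2ccccc2)cc(OCc2ccccc2)c1C(=O)OC | intermediate
16 | 2,4-bis(benzyloxy)-6-methylbenzoic acid | Cc1cc(OCc2ccccc2)cc(OCc2ccccc2)c1C(=O)O | intermediate
17 | (S)-pent-4-en-2-ol | C[C@H](O)CC=C | starting material
18 | (2R)-pent-4-en-2-yl 2,4-bis(benzyloxy)-6-methylbenzoate | Cc1cc(OCc2ccccc2)cc(OCc2ccccc2)c1C(=O)O[C@H](C)CC=C | intermediate
19 | methyl (R)-3-hydroxybutanoate | C[C@@H](O)CC(=O)OC | starting material
20 | methyl (R)-3-(benzyloxy)butanoate | C[C@@H](OCc1ccccc1)CC(=O)OC | intermediate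
21 | (R)-3-(benzyloxy)-N-methoxy-N-methylbutanamide | C[C@@H](OCc1ccccc1)CC(=O)N(C)OC | intermediate
22 | benzylic lithium derivative of 18 | [Li]Cc1cc(OCc2ccccc2)cc(OCc2ccccc2)c1C(=O)O[C@H](C)CC=C | intermediate
23 | (2R)-pent-4-en-2-yl 2,4-bis(benzyloxy)-6-[(4R)-4-(benzyloxy)-2-oxopentyl]benzoate | C[C@@H](OCc1ccccc1)CC(=O)Cc1cc(OCc2ccccc2)cc(OCc2ccccc2)c1C(=O)O[C@H](C)CC=C | intermediate
24 | (2R)-4,5-dihydroxypentan-2-yl 2,4-bis(benzyloxy)-6-[(4R)-4-(benzyloxy)-2-oxopentyl]benzoate (both C4 epimers) | C[C@@H](OCc1ccccc1)CC(=O)Cc1cc(OCc2ccccc2)cc(OCc2ccccc2)c1C(=O)O[C@H](C)CC(O)CO | intermediate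
25 | (2R)-4-oxobutan-2-yl 2,4-bis(benzyloxy)-6-[(4R)-4-(benzyloxy)-2-oxopentyl]benzoate | C[C@@H](OCc1ccccc1)CC(=O)Cc1cc(OCc2ccccc2)cc(OCc2ccccc2)c1C(=O)O[C@H](C)CC=O | intermediate
26 | (3R)-3-({2,4-bis(benzyloxy)-6-[(4R)-4-(benzyloxy)-2-oxopentyl]benzoyl}oxy)butanoic acid | C[C@@H](OCc1ccccc1)CC(=O)Cc1cc(OCc2ccccc2)cc(OCc2ccccc2)c1C(=O)O[C@H](C)CC(=O)O | intermediate
27 | hexabenzyl-protected Hansforester I (four aryl benzyl ethers, benzyl ether of the pentyl-chain alcohol, benzyl ester of the terminal acid) | C[C@H](Cc1cc(OCc2ccccc2)cc(OCc2ccccc2)c1C(=O)O[C@H](C)CC(=O)OCc1ccccc1)OC(=O)C[C@@H](C)OC(=O)c1c(OCc2ccccc2)cc(OCc2ccccc2)cc1CC(=O)C[C@@H](C)OCc1ccccc1 | intermediate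
28 | Hansforester I | C[C@H](Cc1cc(O)cc(O)c1C(=O)O[C@H](C)CC(=O)O)OC(=O)C[C@@H](C)OC(=O)c1c(O)cc(O)cc1CC(=O)C[C@@H](C)O | target

**Step count**

Total: 14 steps. Longest linear sequence: 7 steps (steps 1, 2, 3, 5, 6, 13, 14).

**Steps most likely to fail**

Step 2. The electron-rich acid may lose carbon dioxide by palladium-mediated protodecarboxylation before C6–H is palladated, or the volatile epoxide may be consumed by the fluorinated solvent before the palladacycle captures it. The fallback makes the same aryl–CH2 bond with reversed polarity and brings in the carboxyl carbon afterwards. It sets out from epoxide 4 and bought 1-bromo-3,5-bis(benzyloxy)benzene (Brc1cc(OCc2ccccc2)cc(OCc2ccccc2)c1). Bromine–lithium exchange (n-BuLi, THF, −78 °C) would give 3,5-bis(benzyloxy)phenyllithium F1, which should open 4 at its CH2 carbon in the presence of BF3·OEt2 to give, after NH4Cl quench, (2R)-1-[3,5-bis(benzyloxy)phenyl]propan-2-ol F2. Bromination with NBS (MeCN, 0 °C) is expected ortho to the side chain and para to a benzyloxy group, giving (2R)-1-[2-bromo-3,5-bis(benzyloxy)phenyl]propan-2-ol F3. Carbonylative lactonization (Pd(OAc)2, 1,3-bis(diphenylphosphino)propane, CO, K2CO3, DMF, 90 °C) would then come back to the route at lactone 6.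

Step 5. The phosphonium-activated β-hydroxy ester may undergo β-elimination to benzyl crotonate instead of SN2 displacement by the carboxylate. The fallback forms the ester by acyl substitution with retention. It sets out from acid 9, which 1-chloro-N,N,2-trimethylprop-1-en-1-amine (CH2Cl2, 0 °C) should convert under neutral conditions into 2,4-bis(benzyloxy)-6-[(2R)-2-(tert-butyldimethylsilyloxy)propyl]benzoyl chloride F4. Benzyl (R)-3-hydroxybutanoate F5, made from 19 in the same way as 11 (BnOH, Ti(OiPr)4), would then be acylated by F4 (Et3N, DMAP, CH2Cl2, 0 °C), returning to the route at 12 with the (R) configuration supplied by the alcohol.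

Step 11. The lithiated ester may attack the ester carbonyl of a second molecule of 18 (self-condensation) in competition with acylation by the amide. The fallback acylates before esterifying. It sets out from acid 16 and amide 21: LiN(iPr)2 (2.2 equiv, THF, −78 to −20 °C) would give dilithiated 2,4-bis(benzyloxy)-6-methylbenzoic acid F6, which carries no ester to condense with. Acylation of F6 with 21 and an HCl quench should give 2,4-bis(benzyloxy)-6-[(4R)-4-(benzyloxy)-2-oxopentyl]benzoic acid F7, and Mitsunobu esterification of F7 with 17 (PPh3, DIAD, THF) comes back to the route at 23.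

**Further compounds**

F1 | step 2 | 3,5-bis(benzyloxy)phenyllithium | [Li]c1cc(OCc2ccccc2)cc(OCc2ccccc2)c1
F2 | step 2 | (2R)-1-[3,5-bis(benzyloxy)phenyl]propan-2-ol | C[C@@H](O)Cc1cc(OCc2ccccc2)cc(OCc2ccccc2)c1
F3 | step 2 | (2R)-1-[2-bromo-3,5-bis(benzyloxy)phenyl]propan-2-ol | C[C@@H](O)Cc1cc(OCc2ccccc2)cc(OCc2ccccc2)c1Br
F4 | step 5 | 2,4-bis(benzyloxy)-6-[(2R)-2-(tert-butyldimethylsilyloxy)propyl]benzoyl chloride | C[C@@H](O[Si](C)(C)C(C)(C)C)Cc1cc(OCc2ccccc2)cc(OCc2ccccc2)c1C(=O)Cl
F5 | step 5 | benzyl (R)-3-hydroxybutanoate | C[C@@H](O)CC(=O)OCc1ccccc1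
F6 | step 11 | dilithiated 2,4-bis(benzyloxy)-6-methylbenzoic acid (lithium carboxylate, benzylic lithium) | [Li]Cc1cc(OCc2ccccc2)cc(OCc2ccccc2)c1C(=O)O[Li]
F7 | step 11 | 2,4-bis(benzyloxy)-6-[(4R)-4-(benzyloxy)-2-oxopentyl]benzoic acid | C[C@@H](OCc1ccccc1)CC(=O)Cc1cc(OCc2ccccc2)cc(OCc2ccccc2)c1C(=O)O
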